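**Retrosynthetic overview**
- The target is reached from its tris(allyl ether) by deallylation. The tris(allyl ether) comes from the N5-acyl diamine and two equivalents of (E)-4-(allyloxy)cinnamoyl chloride (N1 and N10 amides), and the diamine from the corresponding diazide by Staudinger reduction.
- The chain is numbered N1-C2-C3-C4-N5-C6-C7-C8-C9-N10. The N5 amide together with its three-carbon arm C4-C3-C2 is a masked 2-styryl-5,6-dihydro-4H-1,3-oxazine: the ring nitrogen is N5, the ring carbons 4, 5 and 6 are C4, C3 and C2, and the ring oxygen becomes the N5 amide oxygen.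
- The diazide is cut at N5–C6 (N-alkylation of the oxazine by 4-azidobutyl triflate) and at C2–N1 (azide opening of the oxazinium ion at its O–CH2 carbon).
- The oxazine comes from (E)-4-(allyloxy)cinnamic acid (Doebner condensation of 4-(allyloxy)benzaldehyde with malonic acid) and 3-aminopropan-1-ol; the triflate comes from 4-chlorobutan-1-ol and sodium azide.
- Ring order: the oxazine is the only ring made (step 4) and it is opened again in step 7; the three benzene rings are bought.

Key step: step 7

Remark on the chemistry: the phenols are carried as allyl ethers, which should be inert to triflate, azide, phosphine and acid chloride and are removed at the end under neutral conditions by zerovalent palladium. The E-geometry of all three alkenes is set in the Doebner condensation and is not touched afterwards.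
Remark on handling: the small azides 12 and 13 are kept in solution behind a shield, and sodium azide is never combined with dichloromethane or acid.

**Step 1**
Reactants: 1 4-(allyloxy)benzaldehyde; 2 malonic acid
Product: 4 (E)-3-[4-(allyloxy)phenyl]acrylic acid, via arylidenemalonic acid 3 (not isolated)
Conditions: pyridine, piperidine (cat.), 100 °C; acidic work-up
Reagents that add atoms: none
Why: Knoevenagel condensation in the Doebner modification, in which decarboxylation of the arylidenemalonic acid should give the thermodynamically favoured E-cinnamic acid while the allyl aryl ether stays far below Claisen temperatures.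

**Step 2**
Reactants: 4 (E)-3-[4-(allyloxy)phenyl]acrylic acid
Product: 5 (E)-3-[4-(allyloxy)phenyl]acryloyl chloride
Conditions: (COCl)2, DMF (cat.), CH2Cl2, 0 °C to rt; evaporate, use crude
Reagents that add atoms: oxalyl chloride, O=C(Cl)C(=O)Cl
Why: Acid chloride formation through the catalytic Vilsmeier-type chloroiminium species, which should leave the aryl allyl ether and the conjugated E-alkene unchanged.

**Step 3**
Reactants: 5 (E)-3-[4-(allyloxy)phenyl]acryloyl chloride; 6 3-aminopropan-1-ol
Product: 7 (E)-3-[4-(allyloxy)phenyl]-N-(3-hydroxypropyl)acrylamide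
Conditions: 6 (1.2 equiv), Et3N, CH2Cl2, 0 °C, slow addition of 5
Reagents that add atoms: none
Why: N-acylation of an amino alcohol with an acid chloride, in which the primary amine should outcompete the primary alcohol at 0 °C.

**Step 4**
Reactants: 7 (E)-3-[4-(allyloxy)phenyl]-N-(3-hydroxypropyl)acrylamide
Product: 9 2-[(E)-4-(allyloxy)styryl]-5,6-dihydro-4H-1,3-oxazine, via mesylate 8 (not isolated)
Conditions: MsCl, Et3N, CH2Cl2, 0 °C; aqueous wash; then KOtBu, THF, 0 °C to rt; purification on Et3N-deactivated silica
Reagents that add atoms: none
Why: Cyclodehydration by O-sulfonylation and intramolecular O-alkylation of the amidate, a 6-exo-tet closure that should win over N-attack because the latter would need a four-membered ring.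

**Step 5**
Reactants: 10 4-chlorobutan-1-ol; 11 sodium azide
Product: 12 4-azidobutan-1-ol
Conditions: NaN3 (1.5 equiv), DMF, 70 °C; extractive work-up, not distilled
Reagents that add atoms: none
Why: SN2 displacement of a primary chloride by azide under near-neutral conditions, where base-induced closure of 10 to tetrahydrofuran should not compete.

**Step 6**
Reactants: 12 4-azidobutan-1-ol
Product: 13 4-azidobutyl trifluoromethanesulfonate
Conditions: Tf2O, 2,6-lutidine, CH2Cl2, −78 to −20 °C; cold water wash, dried, short silica plug; kept as a cold CH2Cl2 solution and used the same day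
Reagents that add atoms: trifluoromethanesulfonic anhydride, O=S(=O)(OS(=O)(=O)C(F)(F)F)C(F)(F)F
Why: O-triflation of a primary alcohol, in which the hindered base should not be alkylated at low temperature and the alkyl azide is far less nucleophilic than the hydroxyl group.

**Step 7**
Reactants: 9 2-[(E)-4-(allyloxy)styryl]-5,6-dihydro-4H-1,3-oxazine; 13 4-azidobutyl trifluoromethanesulfonate; 11 sodium azide
Product: 15 (E)-3-[4-(allyloxy)phenyl]-N-(4-azidobutyl)-N-(3-azidopropyl)acrylamide, via oxazinium triflate 14 (not isolated)
Conditions: 13 (1.0 equiv), CH2Cl2, −20 °C to rt; CH2Cl2 removed completely under reduced pressure; then NaN3 (2 equiv), dry DMF, 50 °C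
Reagents that add atoms: none
Why: The sp2 nitrogen of the cyclic imidate 9 should displace triflate from 13 in an SN2 step (N5–C6 bond) to give the conjugation-stabilised N-alkyl oxazinium salt 14, and azide should then attack the ring O–CH2 carbon in a second SN2 step (C2–N1 bond) with the amide oxygen as leaving group, so that the imidate unfolds into the tertiary amide 15. The closest known reaction type is the cationic ring-opening polymerisation of 2-oxazines and 2-oxazolines, in which alkyl triflates initiate by this same N-alkylation and sodium azide end-caps the cationic chain end by this same alkyl–oxygen cleavage; here the sequence is stopped after one unit. No ring is closed (the oxazine ring is opened), no stereocentre is formed, and the E-alkene is a spectator. Single insertion rather than oligomerisation is needed, and it should be secured because triflate alkylation is complete at or below room temperature whereas attack of a neutral oxazine on an oxazinium ion needs heating, and because a full equivalent of 13 leaves no free 9 when azide is added. Opening at O–CH2 rather than attack at the imidate carbon or the styryl β-carbon should be secured because azide addition at those positions is reversible while alkyl–oxygen cleavage is irreversible and ends in the amide, and because water, which would open 14 at the imidate carbon to an amino ester, is excluded.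

**Step 8**
Reactants: 15 (E)-3-[4-(allyloxy)phenyl]-N-(4-azidobutyl)-N-(3-azidopropyl)acrylamide
Product: 17 (E)-3-[4-(allyloxy)phenyl]-N-(4-aminobutyl)-N-(3-aminopropyl)acrylamide, via bis(iminophosphorane) 16 (not isolated)
Conditions: PMe3 (2.4 equiv), THF, 0 °C to rt; then H2O, rt; concentrated, dried azeotropically with toluene, used crude at once
Reagents that add atoms: none
Why: Staudinger reduction, in which each azide should give an iminophosphorane with loss of N2 and then the amine on hydrolysis, without touching the alkenes, the allyl ether or the tertiary amide as a hydrogenation would.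

**Step 9**
Reactants: 17 (E)-3-[4-(allyloxy)phenyl]-N-(4-aminobutyl)-N-(3-aminopropyl)acrylamide; 5 (E)-3-[4-(allyloxy)phenyl]acryloyl chloride
Product: 18 N1,N5,N10-tris[(E)-4-(allyloxy)cinnamoyl]spermidine
Conditions: 5 (2.2 equiv), Et3N, CH2Cl2, 0 °C to rt
Reagents that add atoms: none
Why: Amide formation by N-acylation with an acid chloride, in which the two primary amines are the only nucleophiles in the molecule.

**Step 10**
Reactants: 18 N1,N5,N10-tris[(E)-4-(allyloxy)cinnamoyl]spermidine
Product: 19 N(1),N(5),N(10)-(E)-tri-p-coumaroylspermidine
Conditions: Pd(PPh3)4 (cat.), morpholine (excess), THF, rt, argon, in the dark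
Reagents that add atoms: none
Why: Tsuji–Trost-type deallylation, in which zerovalent palladium should ionise each aryl allyl ether to a π-allyl complex and a phenoxide and morpholine should trap the allyl group, under neutral conditions that leave the three cinnamamides and their E-geometry unchanged.

**Compound list**
1 | 4-(allyloxy)benzaldehyde | C=CCOc1ccc(C=O)cc1 | starting material
2 | malonic acid | OC(=O)CC(=O)O | starting material
3 | 2-[4-(allyloxy)benzylidene]malonic acid | C=CCOc1ccc(C=C(C(=O)O)C(=O)O)cc1 | intermediate (not isolated)
4 | (E)-3-[4-(allyloxy)phenyl]acrylic acid | C=CCOc1ccc(/C=C/C(=O)O)cc1 | intermediate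
5 | (E)-3-[4-(allyloxy)phenyl]acryloyl chloride | C=CCOc1ccc(/C=C/C(=O)Cl)cc1 | intermediate
6 | 3-aminopropan-1-ol | NCCCO | starting material
7 | (E)-3-[4-(allyloxy)phenyl]-N-(3-hydroxypropyl)acrylamide | C=CCOc1ccc(/C=C/C(=O)NCCCO)cc1 | intermediate
8 | 3-[(E)-3-[4-(allyloxy)phenyl]acrylamido]propyl methanesulfonate | C=CCOc1ccc(/C=C/C(=O)NCCCOS(C)(=O)=O)cc1 | intermediate (not isolated)
9 | 2-[(E)-4-(allyloxy)styryl]-5,6-dihydro-4H-1,3-oxazine | C=CCOc1ccc(/C=C/C2=NCCCO2)cc1 | intermediate
10 | 4-chlorobutan-1-ol | OCCCCCl | starting material
11 | sodium azide | [N-]=[N+]=[N-].[Na+] | starting material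
12 | 4-azidobutan-1-ol | [N-]=[N+]=NCCCCO | intermediate
13 | 4-azidobutyl trifluoromethanesulfonate | [N-]=[N+]=NCCCCOS(=O)(=O)C(F)(F)F | intermediate
14 | 3-(4-azidobutyl)-2-[(E)-4-(allyloxy)styryl]-5,6-dihydro-4H-1,3-oxazin-3-ium trifluoromethanesulfonate | C=CCOc1ccc(/C=C/C2=[N+](CCCCN=[N+]=[N-])CCCO2)cc1.[O-]S(=O)(=O)C(F)(F)F | intermediate (not isolated)
15 | (E)-3-[4-(allyloxy)phenyl]-N-(4-azidobutyl)-N-(3-azidopropyl)acrylamide | C=CCOc1ccc(/C=C/C(=O)N(CCCCN=[N+]=[N-])CCCN=[N+]=[N-])cc1 | intermediate
16 | (E)-3-[4-(allyloxy)phenyl]-N-[4-(trimethylphosphoranylideneamino)butyl]-N-[3-(trimethylphosphoranylideneamino)propyl]acrylamide | C=CCOc1ccc(/C=C/C(=O)N(CCCCN=P(C)(C)C)CCCN=P(C)(C)C)cc1 | intermediate (not isolated)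
17 | (E)-3-[4-(allyloxy)phenyl]-N-(4-aminobutyl)-N-(3-aminopropyl)acrylamide | C=CCOc1ccc(/C=C/C(=O)N(CCCCN)CCCN)cc1 | intermediate
18 | N1,N5,N10-tris[(E)-4-(allyloxy)cinnamoyl]spermidine | C=CCOc1ccc(/C=C/C(=O)NCCCCN(CCCNC(=O)/C=C/c2ccc(OCC=C)cc2)C(=O)/C=C/c2ccc(OCC=C)cc2)cc1 | intermediate
19 | N(1),N(5),N(10)-(E)-tri-p-coumaroylspermidine | O=C(/C=C/c1ccc(O)cc1)NCCCCN(CCCNC(=O)/C=C/c1ccc(O)cc1)C(=O)/C=C/c1ccc(O)cc1 | target

**Step count**
Total steps: 10. Longest linear sequence: 8 steps (steps 1, 2, 3, 4, 7, 8, 9, 10); steps 5 and 6 form the side branch that joins at step 7.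

**Steps most likely to fail**

Step 7. The cation 14 may be attacked by still unalkylated 9 (chain growth), it may be opened at the imidate carbon by adventitious water, or the azide opening may be slow enough for reversible adducts to divert material. The fallback leaves the linchpin and acylates the intact polyamine. It sets out from 5: purchased spermidine F1 is treated with 5 (3.3 equiv) and Et3N in CH2Cl2 at 0 °C to rt, which should acylate all three nitrogens. It comes back to the route at 18.

Step 6. The azido triflate may destroy itself on warming or concentration through intramolecular alkylation of its own azide, or it may alkylate the base. The fallback keeps azide away from the triflate and introduces both azides last. It sets out from 10 and 9. Alcohol 10 is triflated (Tf2O, 2,6-lutidine, CH2Cl2, −78 °C) to 4-chlorobutyl trifluoromethanesulfonate F2. F2 alkylates 9 in CH2Cl2 to 3-(4-chlorobutyl)-2-[(E)-4-(allyloxy)styryl]-5,6-dihydro-4H-1,3-oxazin-3-ium trifluoromethanesulfonate F3. After complete removal of CH2Cl2, sodium azide (3 equiv) in DMF at 70 °C should open the ring and displace the primary chloride in the same flask. It comes back to the route at 15.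

Step 8. In the free diamine 17 a primary amine sits three or four carbons from the tertiary amide, so the cinnamoyl group may shift from N5 to N1 or N10 through a cyclic tetrahedral intermediate, an amine may add to the conjugated alkene, and the polar diamine may be lost on isolation. The fallback never liberates the amines (Staudinger–Vilarrasa amidation). It sets out from 15 and 5. Diazide 15 is treated with PMe3 (2.05 equiv) in THF at 0 °C to give 16. Acid chloride 5 (2.2 equiv) is added, which should acylate both iminophosphorane nitrogens to the bis(N-acylaminophosphonium) dichloride F4. Aqueous NaHCO3 then cleaves the P–N bonds. It comes back to the route at 18.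

**Further compounds**
F1 | step 7 | spermidine (purchased, not made) | NCCCCNCCCN
F2 | step 6 | 4-chlorobutyl trifluoromethanesulfonate | ClCCCCOS(=O)(=O)C(F)(F)F
F3 | step 6 | 3-(4-chlorobutyl)-2-[(E)-4-(allyloxy)styryl]-5,6-dihydro-4H-1,3-oxazin-3-ium trifluoromethanesulfonate | C=CCOc1ccc(/C=C/C2=[N+](CCCCCl)CCCO2)cc1.[O-]S(=O)(=O)C(F)(F)F
F4 | step 8 | bis(N-acylaminophosphonium) dichloride from 16 and two equivalents of 5 | C=CCOc1ccc(/C=C/C(=O)N(CCCCN(C(=O)/C=C/c2ccc(OCC=C)cc2)[P+](C)(C)C)CCCN(C(=O)/C=C/c2ccc(OCC=C)cc2)[P+](C)(C)C)cc1.[Cl-].[Cl-]
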